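The runs come from a simulation with constants of no real substance; scatter was added.

The trap is to read the 20 h beside north and south-east as the same treatment of the target. I take over-reaction product to form from target already made, so you want to know how long that target has stood in the vessel.

| setting | gamma | theta | alpha | north | south-east | east | north-west |
|---|---|---|---|---|---|---|---|
| starting material | 0.10 M | 0.14 M | 0.22 M | 0.10 M | 0.10 M | 0.10 M (fed, over 10.0 h) | 0.10 M |
| free catalyst | 0.10 mM | 0.10 mM | 0.10 mM | 0.10 mM | 0.10 mM | 0.10 mM | 0.10 mM |
| remark | run made earlier | run made earlier | run made earlier | a closed flask charged with all of it at once and left for 20 h | one stirred flow tank at steady state, fed with the mixture as stated, mean residence time 20 h | a stirred flask in which starting material is dosed at a steady rate over 10.0 h without added volume, worked up at 20 h | plug flow through a tube for 20 h, no back-mixing |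
| time |  |  |  | 20 h |  | 20 h | 20 h |

| run | time / h | target / % | over-reaction product / % |
|---|---|---|---|
| gamma | 2.00 | 5 | 0 |
| gamma | 4.00 | 8 | 1 |
| gamma | 6.00 | 16 | 1 |
| gamma | 8.00 | 21 | 1 |
| gamma | 10.0 | 25 | 1 |
| gamma | 12.0 | 29 | 0 |
| theta | 0.833 | 1 | 0 |
| theta | 2.50 | 7 | 1 |
| theta | 4.00 | 9 | 1 |
| theta | 6.00 | 11 | 2 |
| theta | 10.0 | 23 | 0 |
| theta | 12.0 | 26 | 0 |
| alpha | 0.833 | 2 | 0 |
| alpha | 2.50 | 6 | 0 |
| alpha | 4.00 | 6 | 0 |
| alpha | 6.00 | 12 | 1 |
| alpha | 10.0 | 14 | 0 |
| alpha | 12.0 | 22 | 0 |

(readings scatter by 1.5 percentage points)

- the stated concentrations are those of everything mixed, before any reaction; amounts are the same in each set-up
- the numbers in the tables scatter with a standard deviation of 1.5 percentage points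
- the feed brings no volume worth counting
- the earlier runs were made in a closed, stirred flask

* the set-up with the highest share of target in all that became target or over-reaction product, at the outlet or at the end ("none" if the first two lie within 2 percentage points) (north / south-east / east / north-west / none)
* share of target in all that became target or over-reaction product, at the outlet or at the end, north
* share of target in all that became target or over-reaction product, at the outlet or at the end, south-east
* share of target in all that became target or over-reaction product, at the outlet or at the end, east
* share of target in all that became target or over-reaction product, at the outlet or at the end, north-west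

1. The gamma run reads 16 % target at 6.00 h and 29 % at 12.0 h, a nearly straight rise, so if target forms steadily, north has an age of the target of 10.0 h, the mean time its molecules have stood in the vessel. That is half the elapsed time, and north-west, a tube without back-mixing, reckons the same.

2. South-east looks nearly the same, but its outlet has the composition of the whole stirred contents, so its target is as old as the mean residence time, 20.0 h, which is twice the age in north. You should therefore expect twice the over-reaction product per target there, as long as the loss stays slow.

3. In east I let target start late by half the dosing time of 10.0 h, which gives an age of 7.50 h, shorter than in north.

4. The gamma reading at 10.0 h, 1 % over-reaction product beside 25 % target, gives a pseudo-first-order loss of 0.00800 /h, and you should take this as rough, for that reading of over-reaction product carries a scatter of 1.5 percentage points. This is a target half-life of 86.6 h, longer than 20 h.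

5. With share equal to one over one plus loss times age, I commit to 92.6 % for north and north-west, 86.2 % for south-east and 94.3 % for east. East's lead of 1.7 points is smaller than the margin of 2 points, so my answer is none.

The forecast, higher than my shares, gave 95 % for north and north-west, 92 % for south-east, 96 % for east and none as best, holding that “Dosing forms target later”.

The flask gives 97.7 % for north, 97.7 % for north-west, 95.6 % for south-east and 98.2 % for east, so the best is none.

    starting material + free catalyst ⇌ catalyst intermediate (K = 190 /M, k = 9.30 /M/min)
    catalyst intermediate → free catalyst + target (k = 0.930 /min)
    free catalyst + target → free catalyst + over-reaction product (k = 0.600 /M/min)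

In north, starting material fell to 53.7 % of the charge by 20.0 h while 33.8 % of the catalyst stood as catalyst intermediate, and target reached 45.2 %. Beside this in north, the step from target to over-reaction product, which alone and with the other concentrations as charged gives target a half-life of 190 h, longer than 20 h, made 1.06 %. My shares lie below the flask's, but over-reaction product per target in south-east stands at 1.96 times north's against an age ratio of 2.00, and in east at 0.802 against 0.750.

Read east at 2.0 d: counted as before, as if target formed steadily, its age is 21.5 h, 2.15 times north's, which from north's loss gives an estimated share of 95.2 %. The computed flask holds 93.5 %, with 74.1 % target and 5.14 % over-reaction product.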